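The ring is numbered C1(=O), C2(Me), C3(docosyl), C4(=O), C5(OMe), C6(H). The quinone ring is cut into two three-carbon halves across C1–C6 and C3–C4. The key step exploits the polyketide pattern hidden in the ring: meta oxygens on C1 and C5 and the chain on C3, as in an alkylresorcinol. Copying the biosynthetic Claisen/ring-closure pair, the enolate of acetylacetone adds to the central carbon of an open-chain 2-methyl-2,3-allenoate (C4–C3). A flanking acetyl CH3 then acylates on the ester (C6–C1), and tautomerisation should deliver the fully substituted acylresorcinol in one operation. The acetyl group that acidified C4 is later exchanged for oxygen by Dakin oxidation.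

Key step: step 3

Remark: the target has no stereocentre. Allenoate 5 is axially chiral, is used as the racemate, and loses its axis in step 3. Compounds 1, 3 and 6 are taken as commercial.

Step 1
Reactants: 1 tricosanoic acid
Product: 2 tricosanoyl chloride
Conditions: (COCl)2 (1.5 equiv), cat. DMF, CH2Cl2, 0 °C to 35 °C; volatiles removed
Reagents that add atoms: oxalyl chloride, O=C(Cl)C(=O)Cl
Why: DMF-catalysed acid chloride formation (Vilsmeier-type activation) is routine for saturated fatty acids, and 1 holds no other reactive group.

Step 2
Reactants: 2 tricosanoyl chloride; 3 ethyl 2-(triphenylphosphoranylidene)propanoate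
Product: 5 ethyl 2-methylpentacosa-2,3-dienoate (racemic), via henicosylketene 4 (not isolated)
Conditions: Et3N (1.1 equiv), CH2Cl2, 0 °C to rt
Reagents that add atoms: none
Why: Et3N dehydrochlorinates 2 to ketene 4, and the stabilised ylide 3 olefinates the ketene C=O (Wittig allenoate synthesis); the new allene axis forms as the racemate, which is of no consequence.

Step 3
Reactants: 5 ethyl 2-methylpentacosa-2,3-dienoate; 6 acetylacetone (pentane-2,4-dione)
Product: 8 1-(2-docosyl-4,6-dihydroxy-3-methylphenyl)ethan-1-one, via Michael adduct 7 (not isolated)
Conditions: 6 (1.1 equiv), KOt-Bu (1.0 equiv), THF, 0 °C, then 5, rt; then KOt-Bu (2.5 equiv), 65 °C; 1 M HCl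
Reagents that add atoms: none
Why: The potassium monoenolate of 6 adds through its soft central carbon (future C4) to the electrophilic sp carbon of 5 (future C3) and proton shifts give adduct 7, whose E and Z forms interconvert through the delocalised anion; the extra base then reversibly deprotonates one of the two equivalent acetyl CH3 groups (future C6), which attacks the ester carbonyl (future C1) with loss of ethoxide, and the cyclohexenedione so formed tautomerises to the resorcinol. The closest known reaction type is the Michael–Claisen (Michael–Dieckmann) [3+3] cyclocondensation of β-dicarbonyl anions with acetylenic, allenic or olefinic esters, the laboratory counterpart of the Claisen extension and ring closure of the alkylresorcinol polyketide pathway, with 5 serving as the anhydro form of the β-keto ester diketide. The one new ring closes in a 6-(enolendo)-exo-trig acylation. No stereocentre is formed, and the racemic allene axis of 5 is erased. Regiochemistry is secured because the monoenolate is made before 5 is added (only the central carbon is nucleophilic, so the acetyl group ends on C4), because the allene carries its methyl on the ester-bearing carbon (Me ends on C2, the chain on C3), and because 6 is symmetric (either CH3 gives the same ring). Closure through the enol oxygen is the competing path, but the liberated ethoxide should reverse it, whereas C-acylation becomes irreversible through aromatisation to the bis-phenoxide.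

Step 4
Reactants: 8 1-(2-docosyl-4,6-dihydroxy-3-methylphenyl)ethan-1-one
Product: 11 3-docosyl-5-hydroxy-2-methylcyclohexa-2,5-diene-1,4-dione, via aryl acetate 9 (not isolated), via benzenetriol 10 (not isolated)
Conditions: 30% aq H2O2 (excess), NaOH, THF–H2O, 0 °C to rt; then 1 M HCl
Reagents that add atoms: hydrogen peroxide, OO
Why: Dakin oxidation of an ortho,para-dihydroxyaryl ketone: hydroperoxide adds to the acetyl C=O, the electron-rich aryl group migrates to oxygen, acetate 9 is saponified in situ, and triol 10 is oxidised by the excess peroxide to the hydroxyquinone, whose delocalised anion resists further nucleophilic attack.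

Step 5
Reactants: 11 3-docosyl-5-hydroxy-2-methylcyclohexa-2,5-diene-1,4-dione
Product: 12 3-docosyl-5-methoxy-2-methylcyclohexa-2,5-diene-1,4-dione (target)
Conditions: MeOH–CHCl3, cat. H2SO4, reflux
Reagents that add atoms: methanol, CO
Why: Acid-catalysed addition–elimination at C5 (vinylogous Fischer esterification of a hydroxyquinone) exchanges the only OH for OMe, and the para-quinone ether is the thermodynamic product under these reversible conditions.

Compound list
1 | tricosanoic acid | CCCCCCCCCCCCCCCCCCCCCCC(=O)O | starting material
2 | tricosanoyl chloride | CCCCCCCCCCCCCCCCCCCCCCC(=O)Cl | intermediate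
3 | ethyl 2-(triphenylphosphoranylidene)propanoate | CCOC(=O)C(C)=P(c1ccccc1)(c1ccccc1)c1ccccc1 | starting material
4 | henicosylketene (tricos-1-en-1-one) | CCCCCCCCCCCCCCCCCCCCCC=C=O | intermediate
5 | ethyl 2-methylpentacosa-2,3-dienoate (racemic allene) | CCCCCCCCCCCCCCCCCCCCCC=C=C(C)C(=O)OCC | intermediate
6 | acetylacetone (pentane-2,4-dione) | CC(=O)CC(C)=O | starting material
7 | ethyl (Z)-3-(2,4-dioxopentan-3-yl)-2-methylpentacos-2-enoate (Michael adduct; the Z form cyclises, E and Z interconvert under base) | CCCCCCCCCCCCCCCCCCCCCC/C(C(C(C)=O)C(C)=O)=C(\C)C(=O)OCC | intermediate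
8 | 1-(2-docosyl-4,6-dihydroxy-3-methylphenyl)ethan-1-one | CCCCCCCCCCCCCCCCCCCCCCc1c(C)c(O)cc(O)c1C(C)=O | intermediate
9 | 2-docosyl-4,6-dihydroxy-3-methylphenyl acetate | CCCCCCCCCCCCCCCCCCCCCCc1c(C)c(O)cc(O)c1OC(C)=O | intermediate
10 | 6-docosyl-5-methylbenzene-1,2,4-triol | CCCCCCCCCCCCCCCCCCCCCCc1c(C)c(O)cc(O)c1O | intermediate
11 | 3-docosyl-5-hydroxy-2-methylcyclohexa-2,5-diene-1,4-dione | CCCCCCCCCCCCCCCCCCCCCCC1=C(C)C(=O)C=C(O)C1=O | intermediate
12 | 3-docosyl-5-methoxy-2-methylcyclohexa-2,5-diene-1,4-dione | CCCCCCCCCCCCCCCCCCCCCCC1=C(C)C(=O)C=C(OC)C1=O | target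

Total step count: 5. Longest linear sequence: 5 (1 → 2 → 5 → 8 → 11 → 12).

Steps most likely to fail

Step 3. Ring closure through the enol oxygen (lactonisation) may outrun C-acylation. An acetyl group may also be lost by retro-Claisen cleavage before closure, or the base may isomerise the allene before the Michael addition.
- The fallback sets out from 5 and uses a donor whose two nucleophilic carbons are both doubly activated, so no second hard deprotonation is needed.
- Dimethyl 3-oxopentanedioate with NaH in THF at rt should undergo Michael addition and Dieckmann closure in sequence. This should give dimethyl 4-docosyl-2,6-dihydroxy-5-methylbenzene-1,3-dicarboxylate F1.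
- Saponification and double decarboxylation (KOH, aq EtOH, reflux, then acid and heat) should give 5-docosyl-4-methylbenzene-1,3-diol F2.
- Teuber oxidation with (KSO3)2NO in KH2PO4-buffered H2O–THF then places the oxygen on C4, the only free position para to a hydroxyl group. The sequence comes back to the route at 11.

Step 4. Peroxide addition may be slow, because the ketone is hindered and deactivated by two phenoxides. The electron-rich ring may also be degraded oxidatively in alkaline peroxide.
- The fallback sets out from 8 and moves the oxygen insertion to a protected, neutral substrate.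
- Exhaustive O-methylation (Me2SO4, K2CO3, acetone, reflux) should give 1-(2-docosyl-4,6-dimethoxy-3-methylphenyl)ethan-1-one F3.
- Baeyer–Villiger oxidation (mCPBA, CH2Cl2) should give 2-docosyl-4,6-dimethoxy-3-methylphenyl acetate F4.
- Hydrolysis (LiOH, aq THF) should give 2-docosyl-4,6-dimethoxy-3-methylphenol F5.
- Oxidative demethylation of this para-methoxyphenol with (NH4)2Ce(NO3)6 in MeCN–H2O keeps the C5 methoxy group. The sequence comes back to the route at 12, so step 5 is not needed.

Step 5. Etherification may stay incomplete because the water formed holds back the equilibrium. Hot acid may also cause self-condensation at the free C6–H.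
- The fallback sets out from 11 and replaces the equilibrium exchange by irreversible alkylation followed by regiodefined oxidation.
- Reduction with Na2S2O4 back to 10 and exhaustive methylation in the same flask (Me2SO4, K2CO3, acetone, under N2) should give 3-docosyl-1,2,5-trimethoxy-4-methylbenzene F6.
- (NH4)2Ce(NO3)6 in MeCN–H2O then oxidises the para-dimethoxy pair (C1 and C4) and leaves the C5 methoxy group. The sequence comes back to the route at 12.

Further compounds
F1 | step 3 | dimethyl 4-docosyl-2,6-dihydroxy-5-methylbenzene-1,3-dicarboxylate | CCCCCCCCCCCCCCCCCCCCCCc1c(C)c(O)c(C(=O)OC)c(O)c1C(=O)OC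
F2 | step 3 | 5-docosyl-4-methylbenzene-1,3-diol | CCCCCCCCCCCCCCCCCCCCCCc1cc(O)cc(O)c1C
F3 | step 4 | 1-(2-docosyl-4,6-dimethoxy-3-methylphenyl)ethan-1-one | CCCCCCCCCCCCCCCCCCCCCCc1c(C)c(OC)cc(OC)c1C(C)=O
F4 | step 4 | 2-docosyl-4,6-dimethoxy-3-methylphenyl acetate | CCCCCCCCCCCCCCCCCCCCCCc1c(C)c(OC)cc(OC)c1OC(C)=O
F5 | step 4 | 2-docosyl-4,6-dimethoxy-3-methylphenol | CCCCCCCCCCCCCCCCCCCCCCc1c(C)c(OC)cc(OC)c1O
F6 | step 5 | 3-docosyl-1,2,5-trimethoxy-4-methylbenzene | CCCCCCCCCCCCCCCCCCCCCCc1c(C)c(OC)cc(OC)c1OC
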